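**Plan**

- Retrosynthesis (chromanone numbering): cut O1–C8a (aryl ether, water lost) to an open triol β-ketol; cut C4–C4a to an (S)-β-silyloxy Weinreb amide and a 2,4,6-trioxygenated 3,5-dimethylphenyllithium; cut C6–CH3 and C8–CH3 back to phloroglucinol; cut C2–C3 to stearoyl chloride and Meldrum's acid.
- Enabling feature: ring A (C4a, C5, C6, C7, C8, C8a) is a fully substituted phloroglucinol, the trienol of a cyclohexane-1,3,5-trione, and O1–C8a=C4a–C4=O is a vinylogous ester. In the open ketol the two HO-bearing carbons ortho to the C4 ketone are interchangeable, so the C2 hydroxyl can take the place of either ring OH by addition–elimination.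
- Forward: the C20 chain is made first (β-keto ester, asymmetric hydrogenation, silyl ether, Weinreb amide). Ring A is dressed by three ortho-lithiations of tris-MOM phloroglucinol (CH3, CH3, then the acyl chain). After global deprotection the dihydropyranone ring (ring C) is closed last, on the unprotected compound.
- Stereochemistry: C2 (S) comes from the Noyori hydrogenation with RuCl2[(S)-BINAP] and is carried unchanged, because no later step breaks the C2–O bond or forms a new stereocenter.

Key step: step 10

Remark: the atom numbers of the target are also used for the open-chain precursors; the carbinol carbon keeps the descriptor (S) throughout because the CIP order O > CH2C(=O) > alkyl > H is the same in every intermediate and in the target.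

**Route**

Step 1
Reactants: 1 octadecanoyl chloride (stearoyl chloride); 2 Meldrum's acid (2,2-dimethyl-1,3-dioxane-4,6-dione)
Product: 4 methyl 3-oxoicosanoate, via acyl Meldrum's acid 3 (not isolated)
Conditions: pyridine, CH2Cl2, 0 °C → rt; then MeOH, reflux
Reagents that add atoms: methanol, CO
Why: C-acylation of Meldrum's acid followed by methanolysis with loss of acetone and CO2 (Meldrum's acid β-keto ester synthesis) is the standard two-carbon homologation of an acid chloride.

Step 2
Reactants: 4 methyl 3-oxoicosanoate
Product: 5 methyl (S)-3-hydroxyicosanoate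
Conditions: H2 (10 bar), RuCl2[(S)-BINAP] (0.2 mol %), MeOH–CH2Cl2, 60 °C
Reagents that add atoms: none
Why: Noyori asymmetric hydrogenation of a β-keto ester, in which the ester carbonyl chelates ruthenium and the (S)-BINAP ligand should direct hydride to the face of the C3 ketone that gives the (S)-alcohol, the sense established for 3-oxoalkanoates.

Step 3
Reactants: 5 methyl (S)-3-hydroxyicosanoate
Product: 6 methyl (S)-3-[(tert-butyldimethylsilyl)oxy]icosanoate
Conditions: TBSCl, imidazole, DMF, rt
Reagents that add atoms: tert-butyldimethylsilyl chloride, CC(C)(C)[Si](C)(C)Cl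
Why: Imidazole-promoted silylation of a secondary alcohol (silyl ether protection) masks the hydroxyl so that it survives the Grignard and aryllithium steps.

Step 4
Reactants: 6 methyl (S)-3-[(tert-butyldimethylsilyl)oxy]icosanoate
Product: 7 (S)-3-[(tert-butyldimethylsilyl)oxy]-N-methoxy-N-methylicosanamide
Conditions: MeNH(OMe)·HCl, i-PrMgCl, THF, −20 → 0 °C
Reagents that add atoms: N,O-dimethylhydroxylamine hydrochloride, CNOC.Cl
Why: Aminolysis of the ester by the chloromagnesium amide of N,O-dimethylhydroxylamine (Weinreb amide formation) is well precedented for β-silyloxy esters and does not touch the stereocenter.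

Step 5
Reactants: 8 phloroglucinol (benzene-1,3,5-triol)
Product: 9 1,3,5-tris(methoxymethoxy)benzene
Conditions: NaH, MOMCl, DMF, 0 °C → rt
Reagents that add atoms: chloromethyl methyl ether, COCCl
Why: Williamson-type O-alkylation of the sodium phenoxide with the hard electrophile MOMCl in DMF favours O- over C-alkylation and gives the known tris-acetal.

Step 6
Reactants: 9 1,3,5-tris(methoxymethoxy)benzene
Product: 11 2-methyl-1,3,5-tris(methoxymethoxy)benzene, via aryllithium 10 (not isolated)
Conditions: n-BuLi, THF, 0 °C; then MeI, 0 °C → rt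
Reagents that add atoms: iodomethane, CI
Why: Directed ortho-metalation, since every ring hydrogen of 9 lies between two OMOM groups that bind n-BuLi and acidify that position, followed by SN2 methylation of the aryllithium.

Step 7
Reactants: 11 2-methyl-1,3,5-tris(methoxymethoxy)benzene
Product: 13 2,4-dimethyl-1,3,5-tris(methoxymethoxy)benzene, via aryllithium 12 (not isolated)
Conditions: n-BuLi, THF, 0 °C; then MeI, 0 °C → rt
Reagents that add atoms: iodomethane, CI
Why: A second directed ortho-metalation and methylation, the two remaining ring hydrogens being equivalent and each flanked by two OMOM groups, so that ring lithiation should be preferred to lateral lithiation of the methyl group.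

Step 8
Reactants: 13 2,4-dimethyl-1,3,5-tris(methoxymethoxy)benzene; 7 (S)-3-[(tert-butyldimethylsilyl)oxy]-N-methoxy-N-methylicosanamide
Product: 15 (S)-3-[(tert-butyldimethylsilyl)oxy]-1-[3,5-dimethyl-2,4,6-tris(methoxymethoxy)phenyl]icosan-1-one, via aryllithium 14 (not isolated)
Conditions: n-BuLi (0.95 equiv to 13), THF, 0 °C; then 7 (0.8 equiv), −78 → 0 °C; aq NH4Cl
Reagents that add atoms: none
Why: Directed ortho-metalation of the last ring hydrogen and Weinreb ketone synthesis, in which the lithium-chelated tetrahedral adduct holds until the quench so that the aryllithium adds only once and the stereocenter of 7 is not touched.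

Step 9
Reactants: 15 (S)-3-[(tert-butyldimethylsilyl)oxy]-1-[3,5-dimethyl-2,4,6-tris(methoxymethoxy)phenyl]icosan-1-one
Product: 16 (S)-3-hydroxy-1-(2,4,6-trihydroxy-3,5-dimethylphenyl)icosan-1-one
Conditions: HCl (1.25 M in MeOH), THF, 0 °C → rt, under argon
Reagents that add atoms: none
Why: Acid-catalysed acetal exchange of the three aryl MOM ethers with methanol and acid-mediated cleavage of the secondary silyl ether are standard deprotections that should leave the β-ketol and its stereocenter intact at or below room temperature.

Step 10
Reactants: 16 (S)-3-hydroxy-1-(2,4,6-trihydroxy-3,5-dimethylphenyl)icosan-1-one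
Product: 17 (S)-2-heptadecyl-5,7-dihydroxy-6,8-dimethylchroman-4-one
Conditions: TfOH (10 mol %), HFIP–CH2Cl2 (1:4), 0.02 M, 0 °C → rt
Reagents that add atoms: none
Why: Proposed new method: the acid protonates the C4 carbonyl (or ring carbon C8) of the acylphloroglucinol, which makes C8a, the carbinol carbon of the vinylogous acid HO–C8a=C4a–C4=O, a hydroxy-oxocarbenium carbon of the keto tautomer; the C2 hydroxyl adds there, the geminal ring OH is protonated and leaves as water, and loss of a proton restores the aromatic ring A. The closest known reaction types are the acid-catalysed O-alkylation of phloroglucinol by alcohols through its keto tautomer and the cyclodehydration of 2,2'-dihydroxybenzophenones that carry a phloroglucinol ring to xanthones (second stage of the Grover–Shah–Shah synthesis), in both of which a ring OH of a phloroglucinol is replaced by an oxygen nucleophile; an aliphatic hydroxyl closing a 2,3-dihydro-4-pyranone ring in this way has not been shown. The ring O1–C2–C3–C4–C4a–C8a closes in the 6-exo-trig mode (attack on the protonated C8a=O of the keto form) and is completed by elimination of water. No stereocenter is formed, and C2 keeps its (S) configuration because its C–O bond is never broken, unlike in a Mitsunobu or oxa-Michael closure at C2. Site selectivity is settled by the substrate, since the two oxygen-bearing ortho carbons of 16 are exchanged by rotation about the C4–C4a bond and the C7 carbon cannot be reached by the three-atom tether. The chemoselectivity needed is substitution at C8a ahead of acid-catalysed dehydration of the β-ketol, which would reach the same constitution through an enone and an oxa-Michael addition but as a racemate; it is sought through a non-basic medium (triflate in HFIP) that offers no general base for enolisation, low temperature and the high effective molarity of the six-membered closure, helped by the two C-methyl groups, which raise the share of the keto tautomer of ring A.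

**Compound list**

1 | octadecanoyl chloride (stearoyl chloride) | CCCCCCCCCCCCCCCCCC(=O)Cl | starting material
2 | Meldrum's acid (2,2-dimethyl-1,3-dioxane-4,6-dione) | CC1(C)OC(=O)CC(=O)O1 | starting material
3 | 5-(1-hydroxyoctadecylidene)-2,2-dimethyl-1,3-dioxane-4,6-dione (acyl Meldrum's acid) | CCCCCCCCCCCCCCCCCC(O)=C1C(=O)OC(C)(C)OC1=O | intermediate (not isolated)
4 | methyl 3-oxoicosanoate | CCCCCCCCCCCCCCCCCC(=O)CC(=O)OC | intermediate
5 | methyl (S)-3-hydroxyicosanoate | CCCCCCCCCCCCCCCCC[C@H](O)CC(=O)OC | intermediate
6 | methyl (S)-3-[(tert-butyldimethylsilyl)oxy]icosanoate | CCCCCCCCCCCCCCCCC[C@H](O[Si](C)(C)C(C)(C)C)CC(=O)OC | intermediate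
7 | (S)-3-[(tert-butyldimethylsilyl)oxy]-N-methoxy-N-methylicosanamide | CCCCCCCCCCCCCCCCC[C@H](O[Si](C)(C)C(C)(C)C)CC(=O)N(C)OC | intermediate
8 | phloroglucinol (benzene-1,3,5-triol) | Oc1cc(O)cc(O)c1 | starting material
9 | 1,3,5-tris(methoxymethoxy)benzene | COCOc1cc(OCOC)cc(OCOC)c1 | intermediate
10 | 2,4,6-tris(methoxymethoxy)phenyllithium | [Li]c1c(OCOC)cc(OCOC)cc1OCOC | intermediate (not isolated)
11 | 2-methyl-1,3,5-tris(methoxymethoxy)benzene | Cc1c(OCOC)cc(OCOC)cc1OCOC | intermediate
12 | 3-methyl-2,4,6-tris(methoxymethoxy)phenyllithium | [Li]c1c(OCOC)cc(OCOC)c(C)c1OCOC | intermediate (not isolated)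
13 | 2,4-dimethyl-1,3,5-tris(methoxymethoxy)benzene | Cc1c(OCOC)cc(OCOC)c(C)c1OCOC | intermediate
14 | 3,5-dimethyl-2,4,6-tris(methoxymethoxy)phenyllithium | [Li]c1c(OCOC)c(C)c(OCOC)c(C)c1OCOC | intermediate (not isolated)
15 | (S)-3-[(tert-butyldimethylsilyl)oxy]-1-[3,5-dimethyl-2,4,6-tris(methoxymethoxy)phenyl]icosan-1-one | CCCCCCCCCCCCCCCCC[C@H](O[Si](C)(C)C(C)(C)C)CC(=O)c1c(OCOC)c(C)c(OCOC)c(C)c1OCOC | intermediate
16 | (S)-3-hydroxy-1-(2,4,6-trihydroxy-3,5-dimethylphenyl)icosan-1-one | CCCCCCCCCCCCCCCCC[C@H](O)CC(=O)c1c(O)c(C)c(O)c(C)c1O | intermediate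
17 | (S)-2-heptadecyl-5,7-dihydroxy-6,8-dimethylchroman-4-one | CCCCCCCCCCCCCCCCC[C@H]1CC(=O)c2c(O)c(C)c(O)c(C)c2O1 | target

**Step count and risks**

Total steps: 10. Longest linear sequence: 7 steps (steps 1, 2, 3, 4, 8, 9, 10).

Steps most likely to fail:

1. Step 10 (the proposed new method). Acid-catalysed enolisation of the β-ketol and loss of water may outrun the exchange of the ring hydroxyl at C8a. Re-closure of the resulting enone by oxa-Michael addition would then erode the enantiomeric purity. The ring hydroxyl may also fail to exchange at an acidity that the ketol tolerates. The fallback uses known chemistry and closes ring C at O1–C2 with inversion instead of at O1–C8a with retention. It sets out from 4. Hydrogenation as in step 2 but with RuCl2[(R)-BINAP] should give methyl (R)-3-hydroxyicosanoate F1. Silylation as in step 3 gives methyl (R)-3-[(tert-butyldimethylsilyl)oxy]icosanoate F2. Amidation as in step 4 gives (R)-3-[(tert-butyldimethylsilyl)oxy]-N-methoxy-N-methylicosanamide F3. Addition of aryllithium 14 as in step 8 gives (R)-3-[(tert-butyldimethylsilyl)oxy]-1-[3,5-dimethyl-2,4,6-tris(methoxymethoxy)phenyl]icosan-1-one F4. Methanolic HCl as in step 9 gives (R)-3-hydroxy-1-(2,4,6-trihydroxy-3,5-dimethylphenyl)icosan-1-one F5. An intramolecular Mitsunobu reaction (PPh3, DIAD, THF, 0 °C), in which a chelated ortho phenol displaces the activated C2 oxygen with inversion, then closes ring C and comes back to the route at 17.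

2. Step 8. Addition of the doubly ortho-substituted aryllithium to the amide may be slow, so that α-deprotonation of the amide and β-elimination of the silyloxy group compete. The fallback sets out from 6. Reduction with i-Bu2AlH (toluene, −78 °C) gives (S)-3-[(tert-butyldimethylsilyl)oxy]icosanal F6. Aryllithium 14 (THF, −78 °C) adds to this far more electrophilic aldehyde to give (3S)-3-[(tert-butyldimethylsilyl)oxy]-1-[3,5-dimethyl-2,4,6-tris(methoxymethoxy)phenyl]icosan-1-ol F7 as a mixture of epimers at the benzylic carbon, which is of no consequence. Dess–Martin oxidation (NaHCO3, CH2Cl2) comes back to the route at 15.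

3. Step 9. Premature acid-induced loss of water from the β-ketol, or uncontrolled ring closure, may occur while the acetals are cleaved in protic acid. The fallback sets out from 15 and unmasks in two aprotic stages. HF·pyridine (THF–pyridine, 0 °C → rt) removes only the silyl ether to give (S)-3-hydroxy-1-[3,5-dimethyl-2,4,6-tris(methoxymethoxy)phenyl]icosan-1-one F8. The aryl MOM ethers are then exchanged with TMSOTf and 2,2'-bipyridyl (CH2Cl2, 0 °C) into aryl trimethylsilyl ethers, which are hydrolysed on aqueous work-up, and the route is rejoined at 16.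

**Further compounds**

F1 | step 10 | methyl (R)-3-hydroxyicosanoate | CCCCCCCCCCCCCCCCC[C@@H](O)CC(=O)OC
F2 | step 10 | methyl (R)-3-[(tert-butyldimethylsilyl)oxy]icosanoate | CCCCCCCCCCCCCCCCC[C@@H](O[Si](C)(C)C(C)(C)C)CC(=O)OC
F3 | step 10 | (R)-3-[(tert-butyldimethylsilyl)oxy]-N-methoxy-N-methylicosanamide | CCCCCCCCCCCCCCCCC[C@@H](O[Si](C)(C)C(C)(C)C)CC(=O)N(C)OC
F4 | step 10 | (R)-3-[(tert-butyldimethylsilyl)oxy]-1-[3,5-dimethyl-2,4,6-tris(methoxymethoxy)phenyl]icosan-1-one | CCCCCCCCCCCCCCCCC[C@@H](O[Si](C)(C)C(C)(C)C)CC(=O)c1c(OCOC)c(C)c(OCOC)c(C)c1OCOC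
F5 | step 10 | (R)-3-hydroxy-1-(2,4,6-trihydroxy-3,5-dimethylphenyl)icosan-1-one | CCCCCCCCCCCCCCCCC[C@@H](O)CC(=O)c1c(O)c(C)c(O)c(C)c1O
F6 | step 8 | (S)-3-[(tert-butyldimethylsilyl)oxy]icosanal | CCCCCCCCCCCCCCCCC[C@H](O[Si](C)(C)C(C)(C)C)CC=O
F7 | step 8 | (3S)-3-[(tert-butyldimethylsilyl)oxy]-1-[3,5-dimethyl-2,4,6-tris(methoxymethoxy)phenyl]icosan-1-ol (both epimers at C1) | CCCCCCCCCCCCCCCCC[C@H](O[Si](C)(C)C(C)(C)C)CC(O)c1c(OCOC)c(C)c(OCOC)c(C)c1OCOC
F8 | step 9 | (S)-3-hydroxy-1-[3,5-dimethyl-2,4,6-tris(methoxymethoxy)phenyl]icosan-1-one | CCCCCCCCCCCCCCCCC[C@H](O)CC(=O)c1c(OCOC)c(C)c(OCOC)c(C)c1OCOC
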